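All runs are simulated with made-up constants, noise included.

The vessel was closed and stirred, with the gas phase held, and the two runs differed in the protic impurity.

| setting | maple | cedar | flask |
|---|---|---|---|
| substrate | 2 M | 2 M | 2.0 M |
| gas phase | 81 mM (held) | 81 mM (held) | 81 mM (held) |
| protic impurity | 0.60 M | 0.30 M | 0.600 M |
| remark | the very flask that is asked about, followed so far | run made earlier |  |
| time |  |  | 2.5 min |

maple run (percent of the substrate charged)

| time / s | target / % |
|---|---|
| 10.0 | 14 |
| 12.0 | 15 |
| 15.0 | 18 |
| 20.0 | 20 |
| 30.0 | 20 |

cedar run (percent of the substrate charged)

| time / min | target / % |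
|---|---|
| 0.167 | 14 |
| 0.200 | 15 |
| 0.417 | 23 |
| 0.667 | 19 |
| 1.33 | 8 |
| 2.50 | 3 |

(scatter of a reading: 1.5 percentage points)

- at the start none of the gas phase is in solution

* time up to 2.5 min at which target stands highest
* the amount of target, in percent of the substrate charged, at that time

Maple stopped at 30.0 s of a window of 2.5 min. I turned the question round. For the best to come late, maple's target would have to climb past 20 % after that last reading. Cedar, with [protic impurity] at 0.30 M, went the other way: it fell from 19 % at 0.667 min to 3 % at 2.50 min. That fall of 16 percentage points stood well above the scatter of 1.5 points.

Cedar gave 1.01 /min for the tail constant, the logarithm of the ratio of two late readings divided by the time between them. It is a pseudo-first-order constant, read from readings. A late best in maple needed the constant at zero or below. I froze it, though maple held twice the protic impurity of cedar, and ran it on maple from the last reading. On that estimate maple stood at 2.65 % at 2.5 min, less than 20 %. My reckoning gave no peak, so the peak here is the forecast's.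

The forecast put the best at 21 % at 0.4 min, and said “nothing later in the 2.5 min window should exceed it”.

The flask peaked at 21.1 % at 0.422 min.

    substrate + dissolved gas ⇌ target (K = 26.0 /M, k = 1.30 /M/s)
    dissolved gas + protic impurity → quenched reagent (k = 0.00960 /M/s)
    dissolved gas → decomposed reagent (k = 0.0890 /s)
    gas phase ⇌ dissolved gas, rate k4*(csat - [dissolved gas]) (kL = 0.540 /s)
    substrate → side product (k = 0.0640 /s)

With half the protic impurity, the flask's highest target stood at 21.1 %. Run from the best to 2.5 min, the tail constant gave 2.59 %, and the flask held 2.97 %. Over that stretch the tail constant keeps 12.3 % of the flask's best. The neighbour charged with 0.50 M of substrate reached 29.2 % and kept 12.0 % of that at 2.5 min.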